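**Retrosynthetic overview**

1. Feature: ring A (C4a, C5–C8, C8a, with OMe on C6 and C7) and the aryl group on C1 are the same 3,4-dimethoxyphenyl unit, so C1 can be carried as a non-stereogenic bis(aryl)methine and becomes a stereocentre only when C4 is bonded to C4a of one of the two rings.
2. Phyltetralin 21 ⇐ all-trans 4-aryl-1-tetralone 19 (C4 of the target as C=O) by hydrogenolysis of the aryl ketone.
3. 19 ⇐ lactone 15 + veratrole 16: the C1–aryl bond by Friedel–Crafts alkylation at the benzylic lactone carbon, then the C4–C4a bond by acylation, which closes ring B; ring A and the pendant aryl arrive as intact veratryl units.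
4. 15 ⇐ trans-paraconic acid 11: carboxyl → CH2OMe (arm on C2), then anti α-methoxymethylation of the lactone enolate (arm on C3).
5. 11 ⇐ Evans syn-aldol and lactonisation of succinate half-ester imide 4 with veratraldehyde 5; ring order: γ-lactone (temporary), then ring B.

Key step: step 7

Remark: numbering follows the tetralin core of the target (C1 bears the aryl group, C2 and C3 the methoxymethyl arms, C4 is the benzylic CH2; ring A is the fused dimethoxybenzene ring, ring B the saturated ring); both enantiomers of 4-benzyl-2-oxazolidinone are taken to be commercial, and the (R)-form is needed because the syn-aldol must set the carbon that becomes C2, while the benzylic centre formed with it is ionised in step 7 and need not be controlled.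

**Route**

Step 1
Reactants: 1 (R)-4-benzyl-2-oxazolidinone; 2 methyl 4-chloro-4-oxobutanoate
Product: 4 methyl 4-[(4R)-4-benzyl-2-oxo-1,3-oxazolidin-3-yl]-4-oxobutanoate, via lithium oxazolidinide 3 (not isolated)
Conditions: n-BuLi, THF, −78 °C; then 2, −78 → 0 °C
Reagents that add atoms: none
Why: N-acylation of a lithiated oxazolidinone by an acid chloride, which reacts far faster than the methyl ester end, so the succinate should be attached through one carboxyl only.

Step 2
Reactants: 4 methyl 4-[(4R)-4-benzyl-2-oxo-1,3-oxazolidin-3-yl]-4-oxobutanoate; 5 veratraldehyde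
Product: 9 (4R)-4-benzyl-3-{[(2R,3R)-2-(3,4-dimethoxyphenyl)-5-oxotetrahydrofuran-3-yl]carbonyl}-1,3-oxazolidin-2-one, via boron enolate 6 (not isolated), via boron aldolate 7 (not isolated), via aldol hydroxy ester 8 (not isolated)
Conditions: Bu2BOTf, i-Pr2NEt, CH2Cl2, −78 → 0 °C; 5, −78 → 0 °C; H2O2, pH 7 buffer–MeOH, 0 °C; then PPTS (cat.), CH2Cl2, rt
Reagents that add atoms: none
Why: Evans syn-aldol reaction, in which soft enolisation touches only the imide α-CH2 and gives the Z-boron enolate, which adds to the aldehyde through a closed Zimmerman–Traxler chair on the face away from the benzyl group of the (R)-auxiliary and sets both new centres R (syn), after which the freed benzylic hydroxyl closes the γ-lactone on the methyl ester with the acyl and aryl groups trans.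

Step 3
Reactants: 9 (4R)-4-benzyl-3-{[(2R,3R)-2-(3,4-dimethoxyphenyl)-5-oxotetrahydrofuran-3-yl]carbonyl}-1,3-oxazolidin-2-one
Product: 11 (2R,3R)-2-(3,4-dimethoxyphenyl)-5-oxotetrahydrofuran-3-carboxylic acid, via peroxy acid 10 (not isolated)
Conditions: LiOH, H2O2, THF–H2O, 0 °C; Na2SO3 (aq); HCl to pH 2
Reagents that add atoms: hydrogen peroxide (as LiOOH), OO
Why: Hydroperoxide-mediated cleavage of an N-acyl oxazolidinone attacks the exocyclic carbonyl, sulfite reduces the peroxy acid, and acidification recloses any opened γ-lactone, so no stereocentre should be touched.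

Step 4
Reactants: 11 (2R,3R)-2-(3,4-dimethoxyphenyl)-5-oxotetrahydrofuran-3-carboxylic acid
Product: 12 (4S,5R)-5-(3,4-dimethoxyphenyl)-4-(hydroxymethyl)dihydrofuran-2(3H)-one
Conditions: BH3·SMe2, THF, 0 °C → rt; MeOH, then aqueous work-up
Reagents that add atoms: none
Why: Chemoselective borane reduction of a free carboxylic acid (acyloxyborane pathway), which is much faster than reduction of the lactone.

Step 5
Reactants: 12 (4S,5R)-5-(3,4-dimethoxyphenyl)-4-(hydroxymethyl)dihydrofuran-2(3H)-one
Product: 13 (4S,5R)-5-(3,4-dimethoxyphenyl)-4-(methoxymethyl)dihydrofuran-2(3H)-one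
Conditions: Me3OBF4, 1,8-bis(dimethylamino)naphthalene, CH2Cl2, 0 °C → rt
Reagents that add atoms: trimethyloxonium tetrafluoroborate, C[O+](C)C.F[B-](F)(F)F
Why: O-methylation with Meerwein's salt and a hindered amine needs no alkoxide, so the hydroxymethyl lactone should not translactonise onto the primary oxygen before it is capped.

Step 6
Reactants: 13 (4S,5R)-5-(3,4-dimethoxyphenyl)-4-(methoxymethyl)dihydrofuran-2(3H)-one
Product: 15 (3S,4S,5R)-5-(3,4-dimethoxyphenyl)-3,4-bis(methoxymethyl)dihydrofuran-2(3H)-one, via lithium enolate 14 (not isolated)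
Conditions: LiHMDS (1.05 equiv), THF, −78 °C; MOMCl, −78 → −40 °C
Reagents that add atoms: chloromethyl methyl ether, COCCl
Why: Alkylation of a lactone lithium enolate with an α-chloro ether, in which the electrophile enters anti to the CH2OMe group on the adjacent C4 and so sets C3 as S (3,4-trans).

Step 7
Reactants: 15 (3S,4S,5R)-5-(3,4-dimethoxyphenyl)-3,4-bis(methoxymethyl)dihydrofuran-2(3H)-one; 16 veratrole
Product: 19 (2S,3S,4R)-4-(3,4-dimethoxyphenyl)-6,7-dimethoxy-2,3-bis(methoxymethyl)-3,4-dihydronaphthalen-1(2H)-one, via diaryl acid 17 (not isolated), via mixed anhydride 18 (not isolated)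
Conditions: 16 (2 equiv), TfOH, CH2Cl2, −20 → 0 °C; then TFAA, 0 °C → rt
Reagents that add atoms: none
Why: TfOH ionises the benzylic C5–O bond of the lactone to a para-methoxy-stabilised cation that veratrole captures para to one of its methoxy groups (intermolecular Friedel–Crafts alkylation, the C1–aryl bond of the target), which releases acid 17 with two identical veratryl groups on a carbon that is no longer stereogenic, so the C5 configuration of 15 does not matter. TFAA converts 17 into mixed anhydride 18, and its acyl carbon is attacked by one veratryl ring at the position ortho to the methine and para to a methoxy group, a 6-exo ring-closing Friedel–Crafts acylation that forms the C4–C4a bond and ring B. The closest known reaction type is the acid-mediated one-pot conversion of γ-aryl-γ-butyrolactones and arenes into 4-aryl-1-tetralones. The only new stereocentre, C1, results from the choice between the two diastereotopic rings and is controlled by the fixed neighbouring centre C2: in the half-chair transition state with both CH2OMe arms pseudo-equatorial, the ring that reacts is the one that leaves the spectator aryl pseudo-equatorial, which should give the 1,2-trans, all-trans tetralone. The step needs this group selectivity, closure para and not ortho to methoxy (the ortho site lies between two substituents), and attack by the arene in preference to the ether oxygen of the C2 arm; the electron-rich ring in a six-membered transition state, weakly nucleophilic triflate and trifluoroacetate counter-ions that keep O-acylation reversible, and the use of only two equivalents of veratrole should secure them.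

Step 8
Reactants: 19 (2S,3S,4R)-4-(3,4-dimethoxyphenyl)-6,7-dimethoxy-2,3-bis(methoxymethyl)-3,4-dihydronaphthalen-1(2H)-one
Product: 21 phyltetralin (1R,2S,3S)-1-(3,4-dimethoxyphenyl)-6,7-dimethoxy-2,3-bis(methoxymethyl)-1,2,3,4-tetrahydronaphthalene, via benzylic alcohol 20 (not isolated)
Conditions: H2 (3 atm), 10% Pd/C, AcOH, HClO4 (cat.), rt
Reagents that add atoms: none
Why: Catalytic hydrogenolysis of an aryl ketone whose carbonyl carbon is para to a ring methoxy group, by hydrogenation to the benzylic alcohol and acid-assisted cleavage of the only benzylic C–O bond, with the three stereocentres not involved.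

**Compound list**

1 | (R)-4-benzyl-2-oxazolidinone | O=C1N[C@H](Cc2ccccc2)CO1 | starting material
2 | methyl 4-chloro-4-oxobutanoate | COC(=O)CCC(Cl)=O | starting material
3 | lithium (R)-4-benzyl-2-oxooxazolidin-3-ide | [Li]N1[C@H](Cc2ccccc2)COC1=O | intermediate
4 | methyl 4-[(4R)-4-benzyl-2-oxo-1,3-oxazolidin-3-yl]-4-oxobutanoate | COC(=O)CCC(=O)N1[C@H](Cc2ccccc2)COC1=O | intermediate
5 | veratraldehyde (3,4-dimethoxybenzaldehyde) | COc1ccc(C=O)cc1OC | starting material
6 | dibutylboron (Z)-enolate of 4 | CCCCB(CCCC)O/C(=C\CC(=O)OC)N1[C@H](Cc2ccccc2)COC1=O | intermediate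
7 | dibutylboron aldolate (O-borylated form of 8) | CCCCB(CCCC)O[C@@H](c1ccc(OC)c(OC)c1)[C@@H](CC(=O)OC)C(=O)N1[C@H](Cc2ccccc2)COC1=O | intermediate
8 | methyl (3R)-4-[(4R)-4-benzyl-2-oxo-1,3-oxazolidin-3-yl]-3-[(R)-(3,4-dimethoxyphenyl)(hydroxy)methyl]-4-oxobutanoate | O[C@@H](c1ccc(OC)c(OC)c1)[C@@H](CC(=O)OC)C(=O)N1[C@H](Cc2ccccc2)COC1=O | intermediate
9 | (4R)-4-benzyl-3-{[(2R,3R)-2-(3,4-dimethoxyphenyl)-5-oxotetrahydrofuran-3-yl]carbonyl}-1,3-oxazolidin-2-one | O=C1C[C@@H](C(=O)N2[C@H](Cc3ccccc3)COC2=O)[C@H](c2ccc(OC)c(OC)c2)O1 | intermediate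
10 | (2R,3R)-2-(3,4-dimethoxyphenyl)-5-oxotetrahydrofuran-3-carboperoxoic acid | O=C1C[C@@H](C(=O)OO)[C@H](c2ccc(OC)c(OC)c2)O1 | intermediate
11 | (2R,3R)-2-(3,4-dimethoxyphenyl)-5-oxotetrahydrofuran-3-carboxylic acid | O=C1C[C@@H](C(=O)O)[C@H](c2ccc(OC)c(OC)c2)O1 | intermediate
12 | (4S,5R)-5-(3,4-dimethoxyphenyl)-4-(hydroxymethyl)dihydrofuran-2(3H)-one | O=C1C[C@@H](CO)[C@H](c2ccc(OC)c(OC)c2)O1 | intermediate
13 | (4S,5R)-5-(3,4-dimethoxyphenyl)-4-(methoxymethyl)dihydrofuran-2(3H)-one | O=C1C[C@@H](COC)[C@H](c2ccc(OC)c(OC)c2)O1 | intermediate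
14 | lithium enolate of 13 | [Li]OC1=C[C@@H](COC)[C@H](c2ccc(OC)c(OC)c2)O1 | intermediate
15 | (3S,4S,5R)-5-(3,4-dimethoxyphenyl)-3,4-bis(methoxymethyl)dihydrofuran-2(3H)-one | COC[C@H]1C(=O)O[C@@H](c2ccc(OC)c(OC)c2)[C@@H]1COC | intermediate
16 | veratrole (1,2-dimethoxybenzene) | COc1ccccc1OC | starting material
17 | (2S,3S)-4,4-bis(3,4-dimethoxyphenyl)-2,3-bis(methoxymethyl)butanoic acid | COC[C@@H](C(=O)O)[C@@H](COC)C(c1ccc(OC)c(OC)c1)c1ccc(OC)c(OC)c1 | intermediate
18 | mixed trifluoroacetic anhydride of 17 | COC[C@@H](C(=O)OC(=O)C(F)(F)F)[C@@H](COC)C(c1ccc(OC)c(OC)c1)c1ccc(OC)c(OC)c1 | intermediate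
19 | (2S,3S,4R)-4-(3,4-dimethoxyphenyl)-6,7-dimethoxy-2,3-bis(methoxymethyl)-3,4-dihydronaphthalen-1(2H)-one | COC[C@H]1C(=O)c2cc(OC)c(OC)cc2[C@@H](c2ccc(OC)c(OC)c2)[C@@H]1COC | intermediate
20 | (2S,3S,4R)-4-(3,4-dimethoxyphenyl)-6,7-dimethoxy-2,3-bis(methoxymethyl)-1,2,3,4-tetrahydronaphthalen-1-ol (C1 epimers) | COC[C@H]1C(O)c2cc(OC)c(OC)cc2[C@@H](c2ccc(OC)c(OC)c2)[C@@H]1COC | intermediate
21 | phyltetralin, (1R,2S,3S)-1-(3,4-dimethoxyphenyl)-6,7-dimethoxy-2,3-bis(methoxymethyl)-1,2,3,4-tetrahydronaphthalene | COC[C@H]1Cc2cc(OC)c(OC)cc2[C@@H](c2ccc(OC)c(OC)c2)[C@@H]1COC | target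

**Summary**

Total step count: 8. Longest linear sequence: 8 steps (1 and 2 to 21).

Steps most likely to fail:

1. Step 7 (key step). The acylation may not discriminate well between the two diastereotopic veratryl rings. The acyl electrophile may instead be captured by the ether oxygen of the C2 arm, with loss of the methyl group and lactone formation. The benzylic cation may lose the neighbouring proton and scramble the centre that becomes C2. The β-methoxy ketone product may lose methanol under the acid. The fallback sets out from 15 and comes back at 21; it closes ring B by benzylic cation cyclisation instead of acylation. Hydrogenolysis of the benzylic lactone C–O bond of 15 (H2, Pd/C, AcOH) would give (2S,3S)-4-(3,4-dimethoxyphenyl)-2,3-bis(methoxymethyl)butanoic acid F1. Addition of 3,4-dimethoxyphenyllithium (two equivalents, from 4-bromoveratrole and n-BuLi) to its lithium carboxylate would give (2S,3S)-1,4-bis(3,4-dimethoxyphenyl)-2,3-bis(methoxymethyl)butan-1-one F2. NaBH4 would reduce this to (2S,3S)-1,4-bis(3,4-dimethoxyphenyl)-2,3-bis(methoxymethyl)butan-1-ol F3, both carbinol epimers being usable. TFA in CH2Cl2 would ionise the alcohol, and the veratryl ring on the CH2 group would attack the cation para to methoxy with the aryl group pseudo-equatorial, trans to the neighbouring arm, to give 21 directly. Because the trans-bis(methoxymethyl) unit is locally C2-symmetric, the same enantiomer results although the aryl-bearing carbon now comes from the carboxyl end.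

2. Step 6. The hard chloromethyl ether may alkylate the enolate on oxygen (ketene acetal formation), facial selectivity may be incomplete, or the product may be deprotonated a second time and lose methoxide to an α-methylene lactone. The fallback sets out from 13 and comes back at 15. The lithium enolate of 13 would undergo an aldol reaction with monomeric formaldehyde (cracked paraformaldehyde, THF, −78 °C), again anti to the C4 arm, to give (3S,4S,5R)-5-(3,4-dimethoxyphenyl)-3-(hydroxymethyl)-4-(methoxymethyl)dihydrofuran-2(3H)-one F4. O-methylation under the non-basic conditions of step 5 (Me3OBF4, 1,8-bis(dimethylamino)naphthalene) would then give 15.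

3. Step 8. Acid-promoted loss of methanol from the β-methoxy ketone may precede reduction of the carbonyl group. The intermediate benzylic alcohol may dehydrate to the dihydronaphthalene, whose unselective hydrogenation would scramble C3. The reduction may also stall at the alcohol. The fallback sets out from 19 and comes back at 21 by a Mozingo reduction. Ethane-1,2-dithiol and BF3·OEt2 in CH2Cl2 would convert 19 into (2'S,3'S,4'R)-4'-(3,4-dimethoxyphenyl)-6',7'-dimethoxy-2',3'-bis(methoxymethyl)-3',4'-dihydro-2'H-spiro[1,3-dithiolane-2,1'-naphthalene] F5. Raney nickel in EtOH would desulfurise it to 21 without a cationic or olefinic intermediate at C4.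

**Further compounds**

F1 | step 7 | (2S,3S)-4-(3,4-dimethoxyphenyl)-2,3-bis(methoxymethyl)butanoic acid | COC[C@@H](C(=O)O)[C@@H](COC)Cc1ccc(OC)c(OC)c1
F2 | step 7 | (2S,3S)-1,4-bis(3,4-dimethoxyphenyl)-2,3-bis(methoxymethyl)butan-1-one | COC[C@@H](C(=O)c1ccc(OC)c(OC)c1)[C@@H](COC)Cc1ccc(OC)c(OC)c1
F3 | step 7 | (2S,3S)-1,4-bis(3,4-dimethoxyphenyl)-2,3-bis(methoxymethyl)butan-1-ol (C1 epimers) | COC[C@@H](C(O)c1ccc(OC)c(OC)c1)[C@@H](COC)Cc1ccc(OC)c(OC)c1
F4 | step 6 | (3S,4S,5R)-5-(3,4-dimethoxyphenyl)-3-(hydroxymethyl)-4-(methoxymethyl)dihydrofuran-2(3H)-one | OC[C@H]1C(=O)O[C@@H](c2ccc(OC)c(OC)c2)[C@@H]1COC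
F5 | step 8 | (2'S,3'S,4'R)-4'-(3,4-dimethoxyphenyl)-6',7'-dimethoxy-2',3'-bis(methoxymethyl)-3',4'-dihydro-2'H-spiro[1,3-dithiolane-2,1'-naphthalene] | COC[C@H]1C2(SCCS2)c2cc(OC)c(OC)cc2[C@@H](c2ccc(OC)c(OC)c2)[C@@H]1COC
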